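**Remarks on the chemistry (assumptions and design decisions)**

- Assumption: "prenyl" means 3-methylbut-2-en-1-yl. Positions follow coumarin numbering (O1, C2, C3, C4, C4a, C5 to C8, C8a). Ring A is the benzo ring and ring B is the 2,4-dioxygenated phenyl ring on C3.
- Structure check: aryl carbons C1, C2, C3, C4, C5, C6 of acid 9 become C4a, C5, C6, C7, C8, C8a of coumarin 11. Both structures agree with the target substitution pattern, so no structural correction is needed.
- Design decision for the key step: an E acrylic acid cannot reach C8a. The electrolysis is therefore run under 365 nm light so that the Z isomer 10 is supplied continuously, rather than relying only on bond rotation in the radical cation.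
- Design decision for ring B: the amine between 13 and 15 is kept protonated (14) throughout, so the ortho pivalate cannot migrate from O to N.
- Design decision for the endgame: both deprotections are run in one flask.

## Structural features

The target is a 3-arylcoumarin: a benzene ring (ring A) fused through C4a–C8a to a pyran-2-one ring, whose C3 is joined by a single C–C bond to C1′ of a 2,4-dihydroxyphenyl ring (ring B). Ring A is substituted at every position but C8: a free hydroxyl on C5, a prenyl group on C6, a methoxy group on C7 and the lactone oxygen O1 on C8a. There are no stereocentres, and the prenyl alkene ends in two identical methyl groups, so no configuration has to be set. The only stereochemical element met on the way is the E/Z geometry of an acrylic acid precursor. The fragile groups are these: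

- the prenyl alkene beside the free 5-OH (acid closes it to a dimethylchroman; electrophiles, radicals, singlet oxygen and hydrogenation also attack it);
- the lactone, which strong base opens;
- the electron-rich resorcinol ring B, which is air-sensitive as its phenoxide and whose 2′-OH can attack the lactone.

The real difficulty is the regiochemistry of ring A: three oxygens in a 1,3,5 relationship, each in a different state (O1 acylated, O5 free, O7 methylated), with the prenyl group between O5 and O7 and not on C8. The key step exploits the fact that O1 on C8a is meta to both O5 and O7, and that C8a is the only carbon ortho to C4a that would still carry hydrogen in a 2,4-dioxygenated 3-prenylcinnamic acid. The O1–C8a bond can therefore be made last by oxidative C–H lactonisation, and ring A can come from a commercial resorcinol aldehyde whose two oxygens are already differentiated.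

## Logic of the disconnections

18 ⇒ 16 (through 17). The two ester C–O bonds on ring B and the acetal O–CH2 bond on O5 are restored. The reason is that the C3–C1′ bond is to be made with an aryl radical, so ring B must exist as a diazonium salt without free phenols, and O5 must stay capped until the lactone is in place. The gain is that every earlier intermediate is non-phenolic. The forward step must strip three groups with base and then acid, leave the lactone closed, and keep the freed 5-OH from adding to the neighbouring prenyl alkene.

16 ⇒ 11 + 15. The C3–C1′ bond is cut. This is the most convergent cut, and C3–H of a coumarin is the innate site for aryl radical addition because the adduct radical at C4 is benzylic to the dioxygenated ring A. The gain is two halves of similar size, each without the other's functionality. The forward step needs the aryl radical to prefer C3 over the prenyl alkene and its allylic hydrogens, and the acid set free must be buffered.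

15 ⇒ 13 ⇒ 12. The C–N2+ bond is traced back to C–NO2 and the two ester C–O bonds to phenols. 12 already has nitrogen ortho and para to the two oxygens, so no regiochemistry has to be created. The demand is that the amine stage (14) never exists as a free base.

11 ⇒ 9 (through 10). The O1–C8a bond is cut; this is the strategic disconnection. It removes one of the three ring A oxygens, so ring A needs only the two oxygens that are already differentiated in 1, and the pyranone ring opens to a simple acrylic acid. The forward step must form a C–O bond at an unactivated C–H under oxidation, with the side chain in the cisoid geometry, and leave the prenyl alkene and the O5 acetal intact.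

9 ⇒ 6 + 7. The C3=C4 double bond is cut (C2 and C3 come from 7, with loss of one carboxyl). The gain is a benzaldehyde. The forward condensation must tolerate the acetal and deliver a single alkene isomer.

6 ⇒ 5. The O5–CH2 acetal bond is cut. O5 must be capped because a free ortho phenol would lactonise through O5 and lead into the isomeric 8-prenyl series. The demand is alkylation of a hindered, hydrogen-bonded phenol.

5 ⇒ 4 ⇒ 3 ⇒ 1 + 2. The ring–CH2 bond of the prenyl group is traced by a retro-[3,3] shift to an O-bound tertiary allyl group, its alkene to an alkyne, and the O–C bond to 1 and 2. The only free position ortho to the phenol of 1 is the carbon between the two oxygens, so the prenyl group can only arrive where the target has it. The forward steps need semi-hydrogenation that stops at the alkene, and a rearrangement that proceeds faster than fragmentation.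

## Other disconnections considered

Alternative 1: The cut is at C4–C4a and O1–C2. In the forward sense phloroglucinol A3 is condensed in acid with methyl 2-[2,4-bis(pivaloyloxy)phenyl]-3-(dimethylamino)prop-2-enoate A2. The ring attacks the enamine carbon, dimethylamine is lost, and a neighbouring hydroxyl lactonises to give 3-[2,4-bis(pivaloyloxy)phenyl]-5,7-dihydroxycoumarin A1.
- In favour: the annulation is convergent, A3 is threefold symmetric so the ring closure has no regiochemical question, ring B arrives with C3, and all ring A oxygens are present from the start.
- Against: A1 has two free hydroxyls on C5 and C7 that are hard to tell apart in a coumarin, since there is no peri carbonyl to chelate the 5-OH. Selective O7 methylation is therefore not assured. The prenyl group must still be brought to C6 by a three-step ether/semi-hydrogenation/Claisen sequence on O5. The 2′-ester next to the methyl ester of A2 could divert to a benzofuranone under the acidic conditions.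
- Comparison, structure: the chosen plan is better, because O5 and O7 are differentiated from compound 1 onwards.
- Comparison, mechanism: the alternative is better, because its ring-forming step is established chemistry while step 6 is not.
- Comparison, step economy: the two are about equal (roughly nine operations against ten).

Alternative 2: The cut is at C4a–C8a and O1–C2. In the forward sense Mg(OMe)2 in methanol opens the pyranone of methyl 2-[2,4-bis(methoxymethoxy)phenyl]-4-(4-methoxy-2-oxo-2H-pyran-6-yl)butanoate A5. The carbanion at the future C4a condenses with the unveiled ester to form ring A, and the new hydroxyl lactonises onto the side-chain ester to give racemic 3-[2,4-bis(methoxymethoxy)phenyl]-5-hydroxy-7-methoxychroman-2-one A4.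
- In favour: one cascade builds ring A and the lactone (two rings and two bonds, more than step 6 achieves). O1, O5 and O7 emerge already differentiated, which equals the chosen plan. The 5-OH is free for a later Claisen delivery of the prenyl group to C6. The pyranone-to-resorcinol recyclisation has biomimetic precedent, so the key step is less speculative than step 6.
- Against: A4 lacks both the C3=C4 double bond and the prenyl group, so a dehydrogenation and three prenylation steps must follow. A5 needs its own synthesis. The required enolate sits at the less acidic of two positions flanking the ketone. The endgame needs acid on three acetals beside the prenyl phenol, which is worse than the chosen plan.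
- Comparison, structure: equal on oxygen differentiation. Mechanism: the alternative is better on precedent. Step economy: the chosen plan is shorter by about two steps.

Alternative 3: The cut is at C6–C7. In the forward sense the triene A7 closes thermally by disrotatory six-electron electrocyclisation, and loss of tert-butyldimethylsilanol aromatises ring A to give 3-[2,4-bis(tert-butyldimethylsilyloxy)phenyl]-5-(tert-butyldimethylsilyloxy)-7-methoxy-6-prenylcoumarin A6. A7 is a 3-aryl-2-pyranone carrying a Z silyl enol ether on C5 and a silyl ketene acetal on C6.
- In favour: the connectivity of A7 places every ring A substituent, so no Claisen step, no selective protection and no C–H functionalisation is needed. Prenyl and ring B are both present before ring A exists. The pericyclic step is predictable, which is equal to or better than step 6 in mechanistic certainty. A6 needs only one fluoride treatment to reach the target, which avoids acid beside the prenyl phenol and is better than the chosen endgame.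
- Against: A7 is a densely functionalised pyranone with two hydrolytically labile silyl enol derivatives on adjacent positions. Its assembly would be the longest of the four plans. The double enolisation and silylation must be regioselective on a base-sensitive ring. The central alkene of the triene is part of the pyranone, so closure costs conjugation and may need temperatures at which hydrogen or silyl shifts compete.
- Comparison, structure: the alternative is better on regiochemical certainty in ring A and on the endgame. Mechanism: equal or better. Step economy: clearly worse.

Key step: step 6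

## Route

Step 1
Reactants: 1 2-hydroxy-4-methoxybenzaldehyde; 2 3-chloro-3-methylbut-1-yne
Product: 3 4-methoxy-2-[(2-methylbut-3-yn-2-yl)oxy]benzaldehyde
Conditions: DBU, CuCl2·2H2O (1 mol%), MeCN, 0 °C to rt
Reagents that add atoms: none
Why: Copper-catalysed propargylic O-alkylation: the copper acetylide of 2 ionises to a tertiary propargylic electrophile that the DBU phenoxide captures at oxygen; the method is reliable for hindered and hydrogen-bonded phenols and leaves the aldehyde alone.

Step 2
Reactants: 3 4-methoxy-2-[(2-methylbut-3-yn-2-yl)oxy]benzaldehyde
Product: 4 4-methoxy-2-[(2-methylbut-3-en-2-yl)oxy]benzaldehyde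
Conditions: H2 (1 atm), Lindlar catalyst (Pd/CaCO3 poisoned with Pb(OAc)2), quinoline, EtOAc, rt, stopped after 1 equiv H2
Reagents that add atoms: none
Why: Lindlar semi-hydrogenation of a terminal alkyne to the vinyl group; the poisoned catalyst should not reduce the aryl aldehyde or cleave the tertiary ether.

Step 3
Reactants: 4 4-methoxy-2-[(2-methylbut-3-en-2-yl)oxy]benzaldehyde
Product: 5 2-hydroxy-4-methoxy-3-(3-methylbut-2-en-1-yl)benzaldehyde
Conditions: N,N-diethylaniline, 130 °C, Ar
Reagents that add atoms: none
Why: Aromatic Claisen rearrangement ([3,3] shift then tautomerisation): the only free ortho carbon is the one between the two oxygens, and allylic inversion turns the 1,1-dimethylallyl group into the prenyl group; the phenol formed is stabilised by its hydrogen bond to the aldehyde.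

Step 4
Reactants: 5 2-hydroxy-4-methoxy-3-(3-methylbut-2-en-1-yl)benzaldehyde
Product: 6 4-methoxy-2-(methoxymethoxy)-3-(3-methylbut-2-en-1-yl)benzaldehyde
Conditions: MOMCl, iPr2NEt, CH2Cl2, 0 °C to rt
Reagents that add atoms: chloromethyl methyl ether (MOMCl), COCCl
Why: O-alkylation of the phenol with an α-chloro ether (acetal protection); the acetal is stable to the basic condensation, to the buffered electrolysis and to the carbonate methanolysis that follow.

Step 5
Reactants: 6 4-methoxy-2-(methoxymethoxy)-3-(3-methylbut-2-en-1-yl)benzaldehyde; 7 malonic acid
Product: 9 (E)-3-[4-methoxy-2-(methoxymethoxy)-3-(3-methylbut-2-en-1-yl)phenyl]prop-2-enoic acid, via arylidenemalonic acid 8 (not isolated)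
Conditions: pyridine, piperidine (cat.), 90 °C
Reagents that add atoms: none
Why: Knoevenagel–Doebner condensation: iminium-catalysed condensation gives the arylidenemalonic acid, which decarboxylates in hot pyridine to the thermodynamically preferred E acid; the medium stays basic, so the acetal survives.

Step 6
Reactants: 9 (E)-3-[4-methoxy-2-(methoxymethoxy)-3-(3-methylbut-2-en-1-yl)phenyl]prop-2-enoic acid
Product: 11 7-methoxy-5-(methoxymethoxy)-6-(3-methylbut-2-en-1-yl)-2H-chromen-2-one, via Z-acrylic acid 10 (not isolated)
Conditions: 365 nm LEDs; undivided cell, graphite anode, Pt cathode, constant current (about 2.2 F mol−1, low current density), nBu4NPF6 (0.1 M), 2,6-lutidine (2 equiv), MeCN/HFIP 9:1, 0.02 M, rt, Ar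
Reagents that add atoms: none
Why: Proposed new method: direct 365 nm excitation of the dialkoxycinnamate chromophore interconverts 9 and its Z isomer 10 (classical cinnamate E/Z photoisomerisation, run without oxygen so that no singlet-oxygen ene reaction can touch the prenyl group), which brings the carboxylate within reach of the only ring A C–H ortho to the side chain. At the graphite anode the lutidinium carboxylate of the electron-rich aryl alkene should be oxidised, at a potential expected to lie below those of the isolated trisubstituted alkene, of Kolbe oxidation of the carboxylate and of the product lactone, to a radical cation best drawn as a para-quinoid oxocarbenium ion centred on the C7 methoxy group with the spin at C3; in that form C8a is the β-carbon of an unsaturated oxocarbenium ion and the C3–C4 bond is close to single, so an E radical cation can also rotate into the cisoid geometry. The carboxylate oxygen then adds to C8a in a six-membered closure (6-exo-trig with respect to the C8–C8a π bond), a second one-electron oxidation and loss of the C8a proton to lutidine re-aromatise ring A, and the two protons are reduced to H2 at the cathode, so no chemical oxidant is needed. The closest known reaction types are the anodic dehydrogenative lactonisation of biaryl-2-carboxylic acids to benzocoumarins and the photocatalytic aerobic isomerisation and oxidative cyclisation of cinnamic acids to coumarins; the proposal joins the bond-forming manifold of the first to the substrate class of the second. Site selectivity rests on the substrate: C8a is the only ortho carbon that bears hydrogen, whereas addition at the other ortho carbon (C5) is an ipso attack on a carbon whose oxygen is capped as an acetal, gives an adduct with no group that can leave to restore aromaticity, and is therefore reversible. Lutidine keeps the medium non-acidic so that the O5 acetal survives (its loss would allow lactonisation through O5), HFIP stabilises the radical cation without adding to it, and high dilution disfavours intermolecular ester formation. No stereocentre is formed.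

Step 7
Reactants: 12 4-nitroresorcinol (4-nitrobenzene-1,3-diol)
Product: 13 4-nitro-1,3-phenylene bis(2,2-dimethylpropanoate)
Conditions: PivCl, Et3N, DMAP (cat.), CH2Cl2, 0 °C to rt
Reagents that add atoms: pivaloyl chloride, CC(C)(C)C(=O)Cl
Why: DMAP-catalysed O-acylation of both phenols, including the one hydrogen-bonded to the nitro group; the bulky esters resist solvolysis and acyl transfer in the next steps.

Step 8
Reactants: 13 4-nitro-1,3-phenylene bis(2,2-dimethylpropanoate)
Product: 15 2,4-bis[(2,2-dimethylpropanoyl)oxy]benzenediazonium tetrafluoroborate, via anilinium tetrafluoroborate 14 (not isolated)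
Conditions: H2 (1 atm), Pd/C, HBF4 (48% aq., 2.5 equiv), EtOH, rt; filter under Ar; tBuONO, 0 °C; precipitate with Et2O
Reagents that add atoms: tetrafluoroboric acid, F[B-](F)(F)F.[H+]; tert-butyl nitrite, CC(C)(C)ON=O
Why: Catalytic hydrogenation of the nitro group in the presence of HBF4 gives the anilinium salt directly, so the nitrogen is never a free base and O-to-N pivaloyl transfer from the ortho ester is suppressed; nitrosation and dehydration by the alkyl nitrite (diazotisation) then give the salt, which is precipitated cold.

Step 9
Reactants: 11 7-methoxy-5-(methoxymethoxy)-6-(3-methylbut-2-en-1-yl)-2H-chromen-2-one; 15 2,4-bis[(2,2-dimethylpropanoyl)oxy]benzenediazonium tetrafluoroborate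
Product: 16 4-[7-methoxy-5-(methoxymethoxy)-6-(3-methylbut-2-en-1-yl)-2-oxo-2H-chromen-3-yl]-1,3-phenylene bis(2,2-dimethylpropanoate)
Conditions: Ru(bpy)3Cl2 (2 mol%), NaHCO3 (solid), DMSO, blue LEDs, rt, Ar; 15 (2 equiv) added in portions
Reagents that add atoms: none
Why: Photoredox Meerwein arylation: the excited divalent ruthenium complex reduces 15 to an aryl radical with loss of N2; the radical adds to C3 because this gives the C4 radical benzylic to the dioxygenated ring A, and oxidation by the trivalent ruthenium complex followed by loss of the C3 proton restores the coumarin. C3 selectivity follows the classical Meerwein arylation of coumarins, and bicarbonate takes up the HBF4 so that the acetal is not cleaved.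

Step 10
Reactants: 16 4-[7-methoxy-5-(methoxymethoxy)-6-(3-methylbut-2-en-1-yl)-2-oxo-2H-chromen-3-yl]-1,3-phenylene bis(2,2-dimethylpropanoate)
Product: 18 3-(2,4-dihydroxyphenyl)-5-hydroxy-7-methoxy-6-(3-methylbut-2-en-1-yl)-2H-chromen-2-one, via 5-O-methoxymethyl diol 17 (not isolated)
Conditions: K2CO3, MeOH (degassed), rt; then aq. HCl to pH 1, 40 °C, Ar
Reagents that add atoms: none
Why: Carbonate-mediated transesterification removes both aryl pivalates; acidification in the same flask re-closes any lactone opened by methoxide and hydrolyses the aryl methoxymethyl acetal through its oxocarbenium ion (trapped by methanol). Dilute acid and mild temperature are chosen to keep the freed 5-OH from adding to the prenyl alkene.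

## Compound list

1 | 2-hydroxy-4-methoxybenzaldehyde | COc1ccc(C=O)c(O)c1 | starting material
2 | 3-chloro-3-methylbut-1-yne | C#CC(C)(C)Cl | starting material
3 | 4-methoxy-2-[(2-methylbut-3-yn-2-yl)oxy]benzaldehyde | COc1ccc(C=O)c(OC(C)(C)C#C)c1 | intermediate
4 | 4-methoxy-2-[(2-methylbut-3-en-2-yl)oxy]benzaldehyde | COc1ccc(C=O)c(OC(C)(C)C=C)c1 | intermediate
5 | 2-hydroxy-4-methoxy-3-(3-methylbut-2-en-1-yl)benzaldehyde | COc1ccc(C=O)c(O)c1CC=C(C)C | intermediate
6 | 4-methoxy-2-(methoxymethoxy)-3-(3-methylbut-2-en-1-yl)benzaldehyde | COCOc1c(C=O)ccc(OC)c1CC=C(C)C | intermediate
7 | malonic acid | O=C(O)CC(=O)O | starting material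
8 | 2-{[4-methoxy-2-(methoxymethoxy)-3-(3-methylbut-2-en-1-yl)phenyl]methylidene}propanedioic acid | COCOc1c(C=C(C(=O)O)C(=O)O)ccc(OC)c1CC=C(C)C | intermediate (not isolated)
9 | (E)-3-[4-methoxy-2-(methoxymethoxy)-3-(3-methylbut-2-en-1-yl)phenyl]prop-2-enoic acid | COCOc1c(/C=C/C(=O)O)ccc(OC)c1CC=C(C)C | intermediate
10 | (Z)-3-[4-methoxy-2-(methoxymethoxy)-3-(3-methylbut-2-en-1-yl)phenyl]prop-2-enoic acid | COCOc1c(/C=C\C(=O)O)ccc(OC)c1CC=C(C)C | intermediate (not isolated)
11 | 7-methoxy-5-(methoxymethoxy)-6-(3-methylbut-2-en-1-yl)-2H-chromen-2-one | COc1cc2oc(=O)ccc2c(OCOC)c1CC=C(C)C | intermediate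
12 | 4-nitroresorcinol (4-nitrobenzene-1,3-diol) | O=[N+]([O-])c1ccc(O)cc1O | starting material
13 | 4-nitro-1,3-phenylene bis(2,2-dimethylpropanoate) | O=[N+]([O-])c1ccc(OC(=O)C(C)(C)C)cc1OC(=O)C(C)(C)C | intermediate
14 | 2,4-bis[(2,2-dimethylpropanoyl)oxy]anilinium tetrafluoroborate | [NH3+]c1ccc(OC(=O)C(C)(C)C)cc1OC(=O)C(C)(C)C.F[B-](F)(F)F | intermediate (not isolated)
15 | 2,4-bis[(2,2-dimethylpropanoyl)oxy]benzenediazonium tetrafluoroborate | N#[N+]c1ccc(OC(=O)C(C)(C)C)cc1OC(=O)C(C)(C)C.F[B-](F)(F)F | intermediate
16 | 4-[7-methoxy-5-(methoxymethoxy)-6-(3-methylbut-2-en-1-yl)-2-oxo-2H-chromen-3-yl]-1,3-phenylene bis(2,2-dimethylpropanoate) | COc1cc2oc(=O)c(-c3ccc(OC(=O)C(C)(C)C)cc3OC(=O)C(C)(C)C)cc2c(OCOC)c1CC=C(C)C | intermediate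
17 | 3-(2,4-dihydroxyphenyl)-7-methoxy-5-(methoxymethoxy)-6-(3-methylbut-2-en-1-yl)-2H-chromen-2-one | COc1cc2oc(=O)c(-c3ccc(O)cc3O)cc2c(OCOC)c1CC=C(C)C | intermediate (not isolated)
18 | 3-(2,4-dihydroxyphenyl)-5-hydroxy-7-methoxy-6-(3-methylbut-2-en-1-yl)-2H-chromen-2-one | COc1cc2oc(=O)c(-c3ccc(O)cc3O)cc2c(O)c1CC=C(C)C | target

## Step count and least certain steps

Total: 10 steps. Longest linear sequence: 8 steps (steps 1 to 6, then 9 and 10). The ring B branch is steps 7 and 8.

**Step 6 (key step; the only step that rests on a new method).**
- What may go wrong: the cyclisation may fail to compete with intermolecular trapping of the radical cation (ester oligomerisation, or addition of base or solvent across the alkene). The anode may over-oxidise the product or attack the prenyl alkene. Prolonged irradiation may cause photodimerisation. Anodically generated acid may cleave the O5 acetal, after which the Z acid would lactonise through O5 into the isomeric 8-prenyl series.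
- Fallback (known chemistry; sets out from 6 and returns at 11): the oxygen is placed on the future C8a before the lactone is closed. The aldehyde of 6 is masked in the flask as its lithium α-amino alkoxide with lithium N,N,N′-trimethylethylenediamide (THF, −20 °C). n-BuLi then lithiates the ring position ortho to that group, B(OMe)3 traps the aryllithium, and aqueous work-up gives [2-formyl-5-methoxy-3-(methoxymethoxy)-4-(3-methylbut-2-en-1-yl)phenyl]boronic acid F1. Oxidation with trimethylamine N-oxide, chosen over alkaline peroxide to avoid Dakin oxidation, gives 6-hydroxy-4-methoxy-2-(methoxymethoxy)-3-(3-methylbut-2-en-1-yl)benzaldehyde F2. Wittig olefination of F2 with ethyl (triphenylphosphoranylidene)acetate in refluxing N,N-diethylaniline gives ethyl (Z)-3-[2-hydroxy-4-methoxy-6-(methoxymethoxy)-5-(3-methylbut-2-en-1-yl)phenyl]prop-2-enoate F3 (the E isomer equilibrates at this temperature), which lactonises with loss of ethanol to 11.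

**Step 9.**
- What may go wrong: the aryl radical may add to the prenyl alkene or abstract its allylic hydrogens in competition with C3 addition. It may be reduced by hydrogen abstraction from the solvent. The acetal may be lost if buffering is insufficient.
- Fallback (sets out from 11 and returns at 16): a polar organometallic coupling replaces the radical step. Directed zincation of 11 at C3 with TMPZnCl·LiCl (THF, rt) gives [7-methoxy-5-(methoxymethoxy)-6-(3-methylbut-2-en-1-yl)-2-oxo-2H-chromen-3-yl]zinc chloride F4. Negishi coupling (Pd(OAc)2, SPhos, THF, 50 °C) with 4-bromo-1,3-phenylene bis(2,2-dimethylpropanoate) F5, made from commercial 4-bromoresorcinol with PivCl and Et3N, gives 16.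

**Step 10.**
- What may go wrong: acid-catalysed addition of the freed 5-OH to the prenyl alkene (chroman formation), incomplete acetal cleavage if the acid is kept too mild, and air oxidation of the ring B phenoxide during the basic stage.
- Fallback (sets out from 17, isolated after the carbonate stage and neutral work-up, and returns at 18): the acetal is removed without Brønsted acid. TMSOTf with 2,2′-bipyridyl in CH2Cl2 at 0 °C converts the aryl acetal and the two phenols into 3-[2,4-bis(trimethylsilyloxy)phenyl]-7-methoxy-6-(3-methylbut-2-en-1-yl)-5-(trimethylsilyloxy)-2H-chromen-2-one F6, and aqueous work-up hydrolyses the three silyl ethers to 18.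

**Step 8.**
- What may go wrong: O-to-N acyl transfer if the amine is deprotonated at any point, acid-catalysed ethanolysis of the aryl esters during hydrogenation, and decomposition of the diazonium salt on isolation.
- Fallback (sets out from 12 and returns at 18): ring B is carried as acetals, so no acyl group can migrate and no diazonium salt is isolated. 12 with MOMCl and iPr2NEt gives 2,4-bis(methoxymethoxy)-1-nitrobenzene F7. Hydrogenation (H2, Pd/C, EtOAc) gives the stable 2,4-bis(methoxymethoxy)aniline F8. F8 is diazotised in the flask with tBuONO in the presence of 11 under the irradiation conditions of step 9, to give 3-[2,4-bis(methoxymethoxy)phenyl]-7-methoxy-5-(methoxymethoxy)-6-(3-methylbut-2-en-1-yl)-2H-chromen-2-one F9. One treatment with HCl in MeOH then removes all three acetals to give 18.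

**Step 3.**
- What may go wrong: thermal fragmentation of the tertiary allyl ether back to the phenol with loss of isoprene, a formal [1,3] shift to the O-prenyl ether, or carry-over of over-reduced ether from step 2 that cannot rearrange.
- Fallback (sets out from 1 and returns at 6, replacing steps 1 to 4): 1 with MOMCl and iPr2NEt gives 4-methoxy-2-(methoxymethoxy)benzaldehyde F10. The aldehyde is masked in the flask with lithium N-methylpiperazide, s-BuLi lithiates the ring carbon flanked by the two alkoxy groups, and CuBr·SMe2-mediated coupling with prenyl bromide followed by aqueous work-up gives 6.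

## Further compounds

F1 | step 6 | [2-formyl-5-methoxy-3-(methoxymethoxy)-4-(3-methylbut-2-en-1-yl)phenyl]boronic acid | COCOc1c(C=O)c(B(O)O)cc(OC)c1CC=C(C)C
F2 | step 6 | 6-hydroxy-4-methoxy-2-(methoxymethoxy)-3-(3-methylbut-2-en-1-yl)benzaldehyde | COCOc1c(C=O)c(O)cc(OC)c1CC=C(C)C
F3 | step 6 | ethyl (Z)-3-[2-hydroxy-4-methoxy-6-(methoxymethoxy)-5-(3-methylbut-2-en-1-yl)phenyl]prop-2-enoate | CCOC(=O)/C=C\c1c(O)cc(OC)c(CC=C(C)C)c1OCOC
F4 | step 9 | [7-methoxy-5-(methoxymethoxy)-6-(3-methylbut-2-en-1-yl)-2-oxo-2H-chromen-3-yl]zinc chloride | COc1cc2oc(=O)c([Zn]Cl)cc2c(OCOC)c1CC=C(C)C
F5 | step 9 | 4-bromo-1,3-phenylene bis(2,2-dimethylpropanoate) | Brc1ccc(OC(=O)C(C)(C)C)cc1OC(=O)C(C)(C)C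
F6 | step 10 | 3-[2,4-bis(trimethylsilyloxy)phenyl]-7-methoxy-6-(3-methylbut-2-en-1-yl)-5-(trimethylsilyloxy)-2H-chromen-2-one | COc1cc2oc(=O)c(-c3ccc(O[Si](C)(C)C)cc3O[Si](C)(C)C)cc2c(O[Si](C)(C)C)c1CC=C(C)C
F7 | step 8 | 2,4-bis(methoxymethoxy)-1-nitrobenzene | O=[N+]([O-])c1ccc(OCOC)cc1OCOC
F8 | step 8 | 2,4-bis(methoxymethoxy)aniline | Nc1ccc(OCOC)cc1OCOC
F9 | step 8 | 3-[2,4-bis(methoxymethoxy)phenyl]-7-methoxy-5-(methoxymethoxy)-6-(3-methylbut-2-en-1-yl)-2H-chromen-2-one | COc1cc2oc(=O)c(-c3ccc(OCOC)cc3OCOC)cc2c(OCOC)c1CC=C(C)C
F10 | step 3 | 4-methoxy-2-(methoxymethoxy)benzaldehyde | COCOc1cc(OC)ccc1C=O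
A1 | alternative 1 | 3-[2,4-bis(pivaloyloxy)phenyl]-5,7-dihydroxycoumarin | Oc1cc(O)c2cc(-c3ccc(OC(=O)C(C)(C)C)cc3OC(=O)C(C)(C)C)c(=O)oc2c1
A2 | alternative 1 | methyl 2-[2,4-bis(pivaloyloxy)phenyl]-3-(dimethylamino)prop-2-enoate | COC(=O)C(=CN(C)C)c1ccc(OC(=O)C(C)(C)C)cc1OC(=O)C(C)(C)C
A3 | alternative 1 | phloroglucinol (benzene-1,3,5-triol) | Oc1cc(O)cc(O)c1
A4 | alternative 2 | racemic 3-[2,4-bis(methoxymethoxy)phenyl]-5-hydroxy-7-methoxychroman-2-one | COc1cc(O)c2c(c1)OC(=O)C(c1ccc(OCOC)cc1OCOC)C2
A5 | alternative 2 | racemic methyl 2-[2,4-bis(methoxymethoxy)phenyl]-4-(4-methoxy-2-oxo-2H-pyran-6-yl)butanoate | COC(=O)C(CCc1cc(OC)cc(=O)o1)c1ccc(OCOC)cc1OCOC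
A6 | alternative 3 | 3-[2,4-bis(tert-butyldimethylsilyloxy)phenyl]-5-(tert-butyldimethylsilyloxy)-7-methoxy-6-prenylcoumarin | COc1cc2oc(=O)c(-c3ccc(O[Si](C)(C)C(C)(C)C)cc3O[Si](C)(C)C(C)(C)C)cc2c(O[Si](C)(C)C(C)(C)C)c1CC=C(C)C
A7 | alternative 3 | 3-[2,4-bis(tert-butyldimethylsilyloxy)phenyl]-5-[(1Z)-1-(tert-butyldimethylsilyloxy)-5-methylhexa-1,4-dien-1-yl]-6-[2-(tert-butyldimethylsilyloxy)-2-methoxyethenyl]-2H-pyran-2-one (ketene acetal geometry immaterial) | O=c1oc(C=C(OC)O[Si](C)(C)C(C)(C)C)c(/C(O[Si](C)(C)C(C)(C)C)=C/CC=C(C)C)cc1-c1ccc(O[Si](C)(C)C(C)(C)C)cc1O[Si](C)(C)C(C)(C)C
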